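## Retrosynthetic overview

1. Halimane numbering: ring A = C1–C5 + C10, ring B = C5–C10, C17 on C8, C20 on C9, side chain C11–C16 on C9, acid C18 on C4. The (Z)-cinnamate is made last, by semi-hydrogenation of an aryl ynoate.
2. Ring A is formed second: ring-closing metathesis makes C1=C10, after an acyclic, stereocontrolled C4 methylation and an Ireland–Claisen rearrangement that makes C4–C5 and relays a reagent-set carbinol centre to C5.
3. The side chain is completed by a B-alkyl Suzuki–Miyaura coupling (C12–C13).
4. Ring B is formed first: a catalytic enantioselective Diels–Alder reaction of (E)-2-methylbut-2-enal with a 1-silyloxybutadiene closes C7–C8 and C9–C10 and sets C8 and the quaternary C9 in one event.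
5. Enabling feature: in ring B the pair C8(H)(CH3)–C9(CH3)(C11), with cis methyls, lies between C7H2 and the sp2 carbon C10. This is the imprint of an (E)-trisubstituted enal on a butadiene, and the diene oxygen on C10 later becomes the ketone and enol triflate handle for C1=C10.

Key step: step 2

Remark 1: β denotes the face of ring B that carries C17 and C20; H5, C11 and the CO2H group are α.
Remark 2: the sense of induction of the oxazaborolidinium catalyst in step 2 is assumed; if it is the opposite, the (R)-catalyst is used.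
Remark 3: the C10 configuration of 4, 5, 10, 11 and 12 is drawn for the endo adduct; it is inconsequential, because both epimers converge at enone 13.

## Route

Step 1
Reactants: 1 (E)-but-2-enal
Product: 2 (1E)-1-(triisopropylsilyloxy)buta-1,3-diene
Conditions: i-Pr3SiOTf, Et3N, Et2O, 0 °C to rt
Reagents that add atoms: triisopropylsilyl trifluoromethanesulfonate, CC(C)[Si](OS(=O)(=O)C(F)(F)F)(C(C)C)C(C)C
Why: Soft enolisation of the enal with a silyl triflate and an amine (silyl dienol ether formation) should give the (1E)-diene; no stereocentre is formed.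

Step 2
Reactants: 2 (1E)-1-(triisopropylsilyloxy)buta-1,3-diene; 3 (E)-2-methylbut-2-enal
Product: 4 ring B aldehyde, 1,6-dimethyl-2-(triisopropylsilyloxy)cyclohex-3-ene-1-carbaldehyde (C9: CH3 β, CHO α; C8: CH3 β; C10: OSi α)
Conditions: 20 mol% (S)-3,3-diphenyl-1-(o-tolyl)oxazaborolidinium triflimide (from (S)-α,α-diphenylprolinol, o-tolylboroxine and Tf2NH), CH2Cl2, −78 to −40 °C
Reagents that add atoms: none
Why: The boron Lewis acid binds the s-trans enal and the silyloxydiene adds in a concerted, asynchronous [4+2] cycloaddition (enantioselective Diels–Alder reaction). The closest known type is the chiral oxazaborolidinium-catalysed Diels–Alder reaction of α-substituted enals with dienes, silyloxydienes included. Ring B is closed by a suprafacial [4+2] that forms C7–C8 and C9–C10 together. The C8/C9 relative configuration (C17 and C20 cis, CHO trans to C17) follows from the (E)-geometry of 3, and the absolute configuration from the face shielded by the catalyst; the C10 centre (endo expected) is erased later. The step needs ortho regiochemistry, which the C10 silyloxy donor secures by pairing the unsubstituted terminus C7 with the enal β-carbon C8. It also needs cycloaddition in preference to 1,2-addition at the formyl group, which the bulky silyl group and the low temperature should favour.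

Step 3
Reactants: 4 ring B aldehyde
Product: 5 ring B diene, 4-ethenyl-4,5-dimethyl-3-(triisopropylsilyloxy)cyclohexene (vinyl = C11=C12 on C9)
Conditions: Ph3PCH3Br, KN(SiMe3)2, THF, 0 °C to rt
Reagents that add atoms: methyltriphenylphosphonium bromide, C[P+](c1ccccc1)(c1ccccc1)c1ccccc1.[Br-]
Why: Wittig methylenation of a non-enolisable neopentyl aldehyde should be clean, since the quaternary α-carbon rules out epimerisation and β-elimination of the silyloxy group.

Step 4
Reactants: 6 but-2-yn-1-ol
Product: 7 1-(but-2-ynyloxymethyl)-4-methoxybenzene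
Conditions: NaH, 4-MeOC6H4CH2Cl, Bu4NI (cat.), THF/DMF, 0 °C to rt
Reagents that add atoms: 4-methoxybenzyl chloride, COc1ccc(CCl)cc1
Why: Williamson etherification of a primary propargylic alkoxide.

Step 5
Reactants: 7 1-(but-2-ynyloxymethyl)-4-methoxybenzene
Product: 9 (E)-3-iodobut-2-enyl 4-methoxybenzyl ether, via alkenylzirconocene chloride 8 (not isolated)
Conditions: Cp2Zr(H)Cl (1.3 equiv), THF, 40 °C; then I2, 0 °C
Reagents that add atoms: iodine, II
Why: syn-Hydrozirconation should, after equilibration with a slight excess of Cp2Zr(H)Cl, place zirconium on the methyl-bearing carbon, and iododezirconation with retention gives the (E)-iodide (iodine trans to CH2O).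

Step 6
Reactants: 5 ring B diene; 9 (E)-3-iodobut-2-enyl 4-methoxybenzyl ether
Product: 11 silyl ether with the complete side chain (13E, C15–O-PMB), via B-alkyl-9-BBN borane 10 (not isolated)
Conditions: 9-BBN-H, THF, rt; then 9, PdCl2(dppf) (5 mol%), AsPh3, Cs2CO3, DMF/H2O, rt
Reagents that add atoms: none
Why: 9-BBN-H should hydroborate the monosubstituted vinyl group in preference to the ring cis-alkene, and the B-alkyl Suzuki–Miyaura coupling joins C12 to C13 with retention of the (E)-geometry of 9.

Step 7
Reactants: 11 silyl ether with the complete side chain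
Product: 12 allylic alcohol (C10–OH)
Conditions: Bu4NF, THF, 50 °C
Reagents that add atoms: none
Why: Fluoride cleavage of the hindered secondary silyl ether.

Step 8
Reactants: 12 allylic alcohol
Product: 13 (5,6-cis-dimethyl) 5,6-dimethyl-6-[(E)-5-(4-methoxybenzyloxy)-3-methylpent-3-enyl]cyclohex-2-en-1-one
Conditions: Dess–Martin periodinane, CH2Cl2, rt
Reagents that add atoms: none
Why: Dess–Martin oxidation of the allylic alcohol; both C10 epimers converge on the enone.

Step 9
Reactants: 13 enone
Product: 15 5,6-dimethyl-6-[(E)-5-(4-methoxybenzyloxy)-3-methylpent-3-enyl]cyclohex-1-enyl trifluoromethanesulfonate, via lithium enolate 14 (not isolated)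
Conditions: LiBH(s-Bu)3, THF, −78 °C; then PhNTf2, −78 to 0 °C
Reagents that add atoms: N-phenylbis(trifluoromethanesulfonimide), O=S(=O)(N(c1ccccc1)S(=O)(=O)C(F)(F)F)C(F)(F)F
Why: Conjugate hydride reduction of the β-unsubstituted cyclohexenone (1,2-attack is hindered by the quaternary C9) should give the C10–C5 enolate regiospecifically, which is trapped as the enol triflate.

Step 10
Reactants: 15 enol triflate
Product: 17 1-{5,6-dimethyl-6-[(E)-5-(4-methoxybenzyloxy)-3-methylpent-3-enyl]cyclohex-1-enyl}ethanone, via ethyl enol ether 16 (not isolated)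
Conditions: Bu3Sn–C(OEt)=CH2, Pd(PPh3)4 (5 mol%), LiCl, CuI (10 mol%), THF, 60 °C; then 1 M HCl, rt
Reagents that add atoms: tributyl(1-ethoxyvinyl)stannane, CCCC[Sn](CCCC)(CCCC)C(=C)OCC; water, O
Why: Stille coupling of the enol triflate with an acyl anion equivalent, then enol ether hydrolysis, should give the conjugated methyl ketone.

Step 11
Reactants: 17 methyl ketone
Product: 18 (S)-1-{5,6-dimethyl-6-[(E)-5-(4-methoxybenzyloxy)-3-methylpent-3-enyl]cyclohex-1-enyl}ethanol
Conditions: (R)-2-methyl-CBS-oxazaborolidine (20 mol%), catecholborane, toluene, −78 °C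
Reagents that add atoms: none
Why: CBS reduction with the alkenyl group as the large and methyl as the small substituent should give the (S)-carbinol under reagent control.

Step 12
Reactants: 18 (S)-allylic alcohol; 19 hex-5-enoic acid
Product: 20 hex-5-enoate ester of 18
Conditions: DCC, DMAP (cat.), CH2Cl2, 0 °C to rt
Reagents that add atoms: none
Why: Steglich esterification of the secondary allylic alcohol.

Step 13
Reactants: 20 hex-5-enoate ester
Product: 23 2-{(E)-2-ethylidene-3,4-dimethyl-3-[(E)-5-(4-methoxybenzyloxy)-3-methylpent-3-enyl]cyclohexyl}hex-5-enoic acid (C4–C5 bond β, H5 α; C4 not controlled), via silyl ketene acetal 21 (not isolated), via trimethylsilyl ester 22 (not isolated)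
Conditions: LiN(i-Pr)2 added to 20 and Me3SiCl/Et3N, THF, −78 °C; then 60 °C; then 1 M HCl
Reagents that add atoms: none
Why: Ireland–Claisen rearrangement through a chair [3,3] transition state should pass the carbinol chirality suprafacially to C5; allylic strain with the quaternary C9 should place the carbinol methyl axial (inside), so that the (S)-ester delivers C4 to the β face of C5 and leaves an (E)-ethylidene, and the uncontrolled C4 centre is erased in step 14.

Step 14
Reactants: 23 seco-ring-A acid
Product: 25 2-methyl-2-{(E)-2-ethylidene-3,4-dimethyl-3-[(E)-5-(4-methoxybenzyloxy)-3-methylpent-3-enyl]cyclohexyl}hex-5-enoic acid (C4 quaternary), via dilithium enediolate 24 (not isolated)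
Conditions: LiN(i-Pr)2 (2.5 equiv), THF/DMPU, −78 to 0 °C; then MeI, −78 to 0 °C
Reagents that add atoms: iodomethane, CI
Why: C-Methylation of the carboxylic acid dianion under acyclic 1,2-induction: with C5–H eclipsing the enediolate plane (allylic 1,3-strain), MeI should enter anti to the bulky C10 branch, which gives CH3 β and CO2H α at C4 once ring A is closed.

Step 15
Reactants: 25 methylated seco-ring-A acid
Product: 26 15-(4-methoxybenzyloxy)halima-1(10),13E-dien-18-oic acid
Conditions: second-generation Hoveyda–Grubbs catalyst RuCl2(H2IMes)(=CH–C6H4-2-O-i-Pr) (10 mol%), toluene (2 mM), 80 °C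
Reagents that add atoms: none
Why: Ring-closing metathesis between the terminal alkene and the ethylidene should close ring A as the trisubstituted C1=C10 alkene with loss of propene, helped by the quaternary C4 in the tether.

Step 16
Reactants: 26 PMB ether acid
Product: 27 15-hydroxyhalima-1(10),13E-dien-18-oic acid
Conditions: DDQ, CH2Cl2/pH 7 buffer, 0 °C
Reagents that add atoms: none
Why: Oxidative cleavage of the 4-methoxybenzyl ether by DDQ, which leaves the trisubstituted alkenes and the acid untouched.

Step 17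
Reactants: 27 hydroxy acid; 28 3-phenylprop-2-ynoyl chloride
Product: 29 15-(3-phenylprop-2-ynoyloxy)halima-1(10),13E-dien-18-oic acid
Conditions: 2,6-lutidine, CH2Cl2, −20 °C; aqueous NaHCO3 work-up
Reagents that add atoms: none
Why: O-Acylation of the primary allylic alcohol by the acid chloride; the hindered tertiary acid can at most form a mixed anhydride, which the bicarbonate work-up should hydrolyse back.

Step 18
Reactants: 29 ynoate
Product: 30 CNP0150420.1, 15-[(Z)-cinnamoyloxy]halima-1(10),13E-dien-18-oic acid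
Conditions: H2 (1 atm), Pd/CaCO3 poisoned with Pb(OAc)2 (Lindlar catalyst), quinoline, EtOAc, rt
Reagents that add atoms: none
Why: Lindlar semi-hydrogenation adds H2 syn to the aryl ynoate and should give the (Z)-cinnamate without reducing the trisubstituted alkenes.

## Compound list

1 | (E)-but-2-enal | C/C=C/C=O | starting material
2 | (1E)-1-(triisopropylsilyloxy)buta-1,3-diene | C=C/C=C/O[Si](C(C)C)(C(C)C)C(C)C | intermediate
3 | (E)-2-methylbut-2-enal | C/C=C(\C)C=O | starting material
4 | ring B aldehyde, 1,6-dimethyl-2-(triisopropylsilyloxy)cyclohex-3-ene-1-carbaldehyde (C9: CH3 β, CHO α; C8: CH3 β; C10: OSi α) | O=C[C@]1(C)[C@H](O[Si](C(C)C)(C(C)C)C(C)C)C=CC[C@H]1C | intermediate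
5 | ring B diene, 4-ethenyl-4,5-dimethyl-3-(triisopropylsilyloxy)cyclohexene | C=C[C@]1(C)[C@H](O[Si](C(C)C)(C(C)C)C(C)C)C=CC[C@H]1C | intermediate
6 | but-2-yn-1-ol | CC#CCO | starting material
7 | 1-(but-2-ynyloxymethyl)-4-methoxybenzene | CC#CCOCc1ccc(OC)cc1 | intermediate
8 | (E)-alkenylzirconocene chloride from 7 (Zr on C13, trans to CH2O) | C/C(=C\COCc1ccc(OC)cc1)[Zr](Cl)(C1C=CC=C1)C1C=CC=C1 | intermediate
9 | (E)-3-iodobut-2-enyl 4-methoxybenzyl ether | C/C(I)=C\COCc1ccc(OC)cc1 | intermediate
10 | B-alkyl-9-BBN borane from 5 (boron on C12) | B1(CC[C@]2(C)[C@H](O[Si](C(C)C)(C(C)C)C(C)C)C=CC[C@H]2C)C2CCCC1CCC2 | intermediate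
11 | ring B silyl ether with the side chain C11–C16 (13E, C15–O-PMB) | COc1ccc(COC/C=C(\C)CC[C@]2(C)[C@H](O[Si](C(C)C)(C(C)C)C(C)C)C=CC[C@H]2C)cc1 | intermediate
12 | allylic alcohol (C10–OH α) | COc1ccc(COC/C=C(\C)CC[C@]2(C)[C@H](O)C=CC[C@H]2C)cc1 | intermediate
13 | 5,6-dimethyl-6-[(E)-5-(4-methoxybenzyloxy)-3-methylpent-3-enyl]cyclohex-2-en-1-one (methyls cis) | COc1ccc(COC/C=C(\C)CC[C@]2(C)C(=O)C=CC[C@H]2C)cc1 | intermediate
14 | lithium enolate of the saturated ketone (C10–O–Li, C10=C5) | COc1ccc(COC/C=C(\C)CC[C@]2(C)C(O[Li])=CCC[C@H]2C)cc1 | intermediate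
15 | enol triflate (C10–OTf, C10=C5) | COc1ccc(COC/C=C(\C)CC[C@]2(C)C(OS(=O)(=O)C(F)(F)F)=CCC[C@H]2C)cc1 | intermediate
16 | ethyl enol ether (1-ethoxyvinyl on C10) | COc1ccc(COC/C=C(\C)CC[C@]2(C)C(C(=C)OCC)=CCC[C@H]2C)cc1 | intermediate
17 | methyl ketone (acetyl on C10, C10=C5) | COc1ccc(COC/C=C(\C)CC[C@]2(C)C(C(C)=O)=CCC[C@H]2C)cc1 | intermediate
18 | (S)-allylic alcohol (1-hydroxyethyl on C10) | COc1ccc(COC/C=C(\C)CC[C@]2(C)C([C@H](C)O)=CCC[C@H]2C)cc1 | intermediate
19 | hex-5-enoic acid | C=CCCCC(=O)O | starting material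
20 | hex-5-enoate ester of 18 | COc1ccc(COC/C=C(\C)CC[C@]2(C)C([C@H](C)OC(=O)CCCC=C)=CCC[C@H]2C)cc1 | intermediate
21 | trimethylsilyl ketene acetal of 20 (enol geometry not controlled) | COc1ccc(COC/C=C(\C)CC[C@]2(C)C([C@H](C)OC(=CCCC=C)O[Si](C)(C)C)=CCC[C@H]2C)cc1 | intermediate
22 | trimethylsilyl ester of 23 | COc1ccc(COC/C=C(\C)CC[C@]2(C)/C(=C/C)[C@@H](C(CCC=C)C(=O)O[Si](C)(C)C)CC[C@H]2C)cc1 | intermediate
23 | seco-ring-A acid, (E)-ethylidene on C10, C4–C5 bond β, C4 undefined | COc1ccc(COC/C=C(\C)CC[C@]2(C)/C(=C/C)[C@@H](C(CCC=C)C(=O)O)CC[C@H]2C)cc1 | intermediate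
24 | dilithium enediolate of 23 | COc1ccc(COC/C=C(\C)CC[C@]2(C)/C(=C/C)[C@@H](C(CCC=C)=C(O[Li])O[Li])CC[C@H]2C)cc1 | intermediate
25 | methylated seco-ring-A acid (C4 quaternary) | COc1ccc(COC/C=C(\C)CC[C@]2(C)/C(=C/C)[C@@H]([C@](C)(CCC=C)C(=O)O)CC[C@H]2C)cc1 | intermediate
26 | 15-(4-methoxybenzyloxy)halima-1(10),13E-dien-18-oic acid | COc1ccc(COC/C=C(\C)CC[C@]2(C)C3=CCC[C@](C)(C(=O)O)[C@H]3CC[C@H]2C)cc1 | intermediate
27 | 15-hydroxyhalima-1(10),13E-dien-18-oic acid | C/C(=C\CO)CC[C@]1(C)C2=CCC[C@](C)(C(=O)O)[C@H]2CC[C@H]1C | intermediate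
28 | 3-phenylprop-2-ynoyl chloride | O=C(Cl)C#Cc1ccccc1 | starting material
29 | 15-(3-phenylprop-2-ynoyloxy)halima-1(10),13E-dien-18-oic acid | C/C(=C\COC(=O)C#Cc1ccccc1)CC[C@]1(C)C2=CCC[C@](C)(C(=O)O)[C@H]2CC[C@H]1C | intermediate
30 | CNP0150420.1, 15-[(Z)-cinnamoyloxy]halima-1(10),13E-dien-18-oic acid | C/C(=C\COC(=O)/C=C\c1ccccc1)CC[C@]1(C)C2=CCC[C@](C)(C(=O)O)[C@H]2CC[C@H]1C | target

## Step count and risks

Total step count: 18. Longest linear sequence: 16 (steps 1–3 and 6–18).

The three steps most likely to fail: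

**Step 2.** The catalyst may discriminate poorly between the enal faces, the silyl dienol ether may add 1,2 to the activated formyl group, and the β-methylated dienophile may react slowly. The fallback sets out from 2 and 3 and comes back at 18. The cycloaddition is run without a chiral catalyst (neat at 110 °C, or with 10 mol% EtAlCl2), and racemic 4 is carried through steps 3 and 6 to 10. The reagent-controlled reduction of step 11 then converts racemic 17 into 18 and its diastereomer, the (S)-carbinol on the antipodal ring B F1. The two are separated by chromatography, so absolute control moves from the cycloaddition to the reduction.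

**Step 13.** Chirality transfer may erode if the chair with an equatorial carbinol methyl, or a boat, competes and gives the C5 epimer. The fallback sets out from 15 and comes back at 26; it removes the sacrificial stereocentre and relies on reagent control.
- Methoxycarbonylation of 15 (Pd(OAc)2, dppp, CO, MeOH, Et3N) gives the methyl cyclohexenecarboxylate F2.
- (i-Bu)2AlH reduces it to the primary allylic alcohol F3.
- DCC and DMAP with 19 give the hex-5-enoate F4.
- An enantioselective Ireland–Claisen rearrangement through the chiral boron enolate follows, using 2-bromo-4,5-diphenyl-1,3-bis(p-tolylsulfonyl)-1,3,2-diazaborolidine and Et3N in CH2Cl2, with the enantiomer chosen for β-face attack. It gives the exocyclic-methylene acid F5.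
- Dianion methylation as in step 14 gives the quaternary acid F6.
- Ring-closing metathesis of its 1,1-disubstituted alkene, with loss of ethene, gives 26.

**Step 15.** The ruthenium alkylidene may fail to engage the trisubstituted ethylidene flanked by C9 and C5, and the terminal alkene may oligomerise instead. The fallback sets out from 17 and comes back at 26; it builds ring A by cycloaddition and not by metathesis.
- t-BuMe2SiOTf and Et3N convert 17 into the 2-silyloxydiene F7.
- A Diels–Alder reaction with methyl methacrylate (toluene, 120 °C) gives the silyl enol ether cycloadduct F8. The 2-silyloxy group and the substituted C5 terminus both direct C4 to C5; face and exo/endo isomers would be separated.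
- CsF and PhNTf2 give the enol triflate F9.
- Pd(OAc)2, PPh3, HCO2H and Bu3N reduce it to the methyl ester F10.
- LiSPr in HMPA cleaves the hindered ester to 26.

Further compounds
F1 | step 2 | (S)-carbinol diastereomer of 18 on the antipodal ring B | COc1ccc(COC/C=C(\C)CC[C@@]2(C)C([C@H](C)O)=CCC[C@@H]2C)cc1
F2 | step 13 | methyl cyclohexenecarboxylate (CO2CH3 on C10, C10=C5) | COc1ccc(COC/C=C(\C)CC[C@]2(C)C(C(=O)OC)=CCC[C@H]2C)cc1
F3 | step 13 | primary allylic alcohol (CH2OH on C10) | COc1ccc(COC/C=C(\C)CC[C@]2(C)C(CO)=CCC[C@H]2C)cc1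
F4 | step 13 | hex-5-enoate of F3 | COc1ccc(COC/C=C(\C)CC[C@]2(C)C(COC(=O)CCCC=C)=CCC[C@H]2C)cc1
F5 | step 13 | exocyclic-methylene seco-ring-A acid (C4–C5 bond β, C4 undefined) | COc1ccc(COC/C=C(\C)CC[C@]2(C)C(=C)[C@@H](C(CCC=C)C(=O)O)CC[C@H]2C)cc1
F6 | step 13 | methylated exocyclic-methylene acid (C4 quaternary) | COc1ccc(COC/C=C(\C)CC[C@]2(C)C(=C)[C@@H]([C@](C)(CCC=C)C(=O)O)CC[C@H]2C)cc1
F7 | step 15 | 2-(tert-butyldimethylsilyloxy)diene from 17 | COc1ccc(COC/C=C(\C)CC[C@]2(C)C(C(=C)O[Si](C)(C)C(C)(C)C)=CCC[C@H]2C)cc1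
F8 | step 15 | silyl enol ether cycloadduct (C1–OSi, C1=C10, C4 with CH3 β and CO2CH3 α) | COc1ccc(COC/C=C(\C)CC[C@]2(C)C3=C(O[Si](C)(C)C(C)(C)C)CC[C@](C)(C(=O)OC)[C@H]3CC[C@H]2C)cc1
F9 | step 15 | enol triflate (C1–OTf, C1=C10) | COc1ccc(COC/C=C(\C)CC[C@]2(C)C3=C(OS(=O)(=O)C(F)(F)F)CC[C@](C)(C(=O)OC)[C@H]3CC[C@H]2C)cc1
F10 | step 15 | methyl ester of 26 | COc1ccc(COC/C=C(\C)CC[C@]2(C)C3=CCC[C@](C)(C(=O)OC)[C@H]3CC[C@H]2C)cc1
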